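# Total synthesis proposal for CNP0159470.1, the (4aR,9bS)-configured Z,Z lunarine-type macrocycle

## Analysis of the target

1. The target 18 (C25H31N3O4) is a lunarine-type spermidine alkaloid. Dibenzofuran numbering is used for the core of every compound below. Ring A is the benzene ring (C5a, C6–C9, C9a), ring B the dihydrofuran (O5, C4a, C9b, C9a, C5a), and ring C the cyclohexanone (C1–C4, C4a, C9b; C3=O).
2. Ring D is a 20-membered bis-lactam. It leaves C9b as arm 1 (C9b–CH=CH–C(=O)–N1), runs through N1–(CH2)3–N4H–(CH2)4–N8, and returns as arm 2 (N8–C(=O)–CH=CH–C8) via C9 and C9a, so the unsymmetrical triamine has one fixed orientation.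
3. There are two contiguous stereocentres: the all-carbon quaternary C9b (S; bonded to aryl C9a, a vinyl carbon, C1H2 and C4a) and the ether carbon C4a (R). Rings B and C are cis-fused, and because a trans fusion is out of reach, C4a follows from C9b and only one stereochemical problem is independent.
4. Both alkenes are Z as written, which is the less stable geometry, and the alkene of arm 1 sits on a neopentyl position.
5. The sensitive groups are the β-aryloxy ketone O5–C4a–C4–C3=O (retro-oxa-Michael), the two Z-enamides (light, radicals, reversible conjugate addition) and the free N4H.
6. The difficulty is the combination of four demands: an enantiopure quaternary carbon with two sp2 substituents, two Z-alkenes, and a macrocycle closed in the right orientation.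
7. The feature exploited is this. Because arm 1 is Z, its acyl carbon lies over O5, and the seven atoms O5–C5a–C9a–C9b–CH=CH–C(=O) can be closed to a ring. Two further features add to this: the retro-oxa-Michael retron, and the hidden symmetry of ring C, in which C9b is the para carbon of a latent phenol ring and C1/C2 and C4a/C4 are its enantiotopic halves. Together they invite a bond exchange, in which O5–C4a and N1–C(=O) of 18 are traded for one O5–C(=O) bond in the precursor.

## Retrosynthetic reasoning

**18 ⇒ 17 ⇒ 16 (15).** The O5–C4a bond is cut by a retro-oxa-Michael step, giving 17. The N1–C(=O) bond of arm 1 is then cut and its acyl carbon is reconnected to O5, giving 16, which is stored as its salt 15.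

- 16 is an isomer of 18 in which rings B and D are replaced by one seven-membered aryl lactone spiro-fused to a cyclohexenone.
- The cut is made here because this lactone does three jobs. It locks arm 1 as Z, it masks O5 so that no premature ring closure can occur, and it is the activated ester for the macrolactamisation.
- The forward reaction has to move the acyl group from O5 to N1. The freed phenoxide then closes ring B on the only enone left.

**15 ⇒ 14.** The two ammonium groups are traced back to two tert-butyl carbamates. No skeletal bond is cut. The gain is that the amines stay silent until the last operation.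

**14 ⇒ 13 ⇒ 12.** The C1–C2 single bond is traced back to a second C=C bond.

- This turns the chiral enone into the cross-conjugated dienone 12, in which C9b is prochiral.
- All earlier chemistry therefore becomes achiral, and the absolute configuration depends on one catalytic choice between two enantiotopic enone arms.
- The forward reaction is a desymmetrising conjugate reduction. It is possible only because O5 is tied up in the lactone. With free O5 the dienone would close ring B at once and as a racemate.

**12 ⇒ 11 + 5.** The C=C bond of arm 2 is cut. This joins the whole polyamine chain to the core in one convergent Z-selective olefination of an aromatic aldehyde, the class of aldehyde on which such olefinations are most dependable. The orientation of the triamine is fixed by the choice of 1.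

**11 ⇒ 10.** The C9b–CH= bond of arm 1 is cut and ring C is rearomatised to an anisole.

- The precursor 10 is a flat biaryl ester.
- The forward reaction must make the ipso carbon of the anisole ring attack the terminal alkyne carbon. This creates the quaternary carbon, the dienone and the ring-locked Z-alkene together.
- Cutting C9b–C9a instead would demand an intermolecular para-arylation of a phenol, for which no handle exists in this structure.

**10 ⇒ 8 + 9, and 8 ⇒ 6 + 7.** The ester C–O bond and the biaryl C9a–C9b bond are cut. Both are routine bonds between commercial pieces.

**5 ⇒ 3 + 4, and 3 ⇒ 1 + 2.** The P–C and N8–C(=O) bonds are cut. In 1 only N8 is free, so the chain can be acylated in one direction only.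

## Alternatives that were turned down

**Alternative 1:** the textbook route, core first and lactams last.

- Disconnection: both amide bonds of ring D are cut, giving the tricyclic Z,Z-diacid A2 and the free triamine.
- Forward key steps: an asymmetric Tsuji–Trost etherification sets C4a in the bromoaryl cyclohexenyl ether A1. An intramolecular 5-exo Heck reaction then sets C9b. Redox adjustments, two separate Z-olefinations and a double amide formation follow.
- Reason turned down: the Heck product still carries a ring alkene and a protected hydroxymethyl group, which have to be reworked.
- The two acids of A2 and the two primary amines of the triamine must be told apart by protecting groups, or constitutional isomers of ring D will form.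
- Externally activated Z-acrylic acids lose geometry through reversible addition of the nucleophilic additives used for activation.
- The count would be well above fifteen steps, and no single step carries much of the problem.

**Alternative 2:** biomimetic oxidative phenol coupling.

- Disconnection: C9a–C9b and O5–C4a are cut, giving the open bis-amide A3.
- Forward key step: a one-electron oxidation with ortho–para coupling closes ring D to the dienone phenol A4, which closes ring B by itself. An enone reduction ends the route.
- Reason turned down: in a 4-hydroxycinnamoyl phenoxyl radical the spin density sits on O, the ortho carbons and the side-chain β-carbon. Bond formation at the fully substituted para carbon therefore has to beat the lignan-type couplings.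
- Both phenol rings of A3 are equally oxidisable, so the orientation of the triamine is not controlled.
- Radical conditions erode the Z geometry.
- A4 cyclises spontaneously, which leaves no room for a chiral catalyst.

**Alternative 3:** dearomative Diels–Alder construction of ring C.

- Disconnection: C9b–C1 and C4a–C4 are cut, giving the 3-formylbenzofuran A5 and a 2-silyloxybuta-1,3-diene.
- Forward key step: a [4+2] cycloaddition on the C2=C3 bond of the furan ring gives the keto aldehyde A6 with both stereocentres set suprafacially. The regiochemistry is correct, because the formyl-bearing carbon ends up para to the oxygenated diene carbon.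
- Reason turned down: that double bond is part of an aromatic ring and also of a vinylogous ester, so its acceptor orbital is raised by O-donation.
- The forcing conditions this implies are not compatible with control by a chiral Lewis acid.
- Two olefinations, a cross-coupling and the whole macrocycle problem would still remain after the key step.

Key step: step 9

Assumption: both C=C bonds are taken as Z exactly as the SMILES string writes them. The (S,S) ligand is written in step 7, and its mirror image is to be used if the sense of induction on this spiro substrate turns out to be opposite.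

## Route

Step 1
Reactants: 1 N1,N4-bis-Boc-spermidine; 2 bromoacetyl bromide
Product: 3 N8-bromoacetyl-N1,N4-bis-Boc-spermidine
Conditions: Et3N, CH2Cl2, −78 °C to 0 °C
Reagents that add atoms: none
Why: Acylation of the only free (primary) amine of 1 by the acyl bromide end of 2 (Schotten–Baumann-type N-acylation). At low temperature the alkyl bromide is not touched and both carbamates are inert.

Step 2
Reactants: 3 N8-bromoacetyl-N1,N4-bis-Boc-spermidine; 4 diphenyl phosphite
Product: 5 diphenyl phosphonoacetamide of the protected chain
Conditions: Et3N, CH2Cl2, 0 °C to rt
Reagents that add atoms: none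
Why: Michaelis–Becker alkylation, in which the phosphite anion formed by the amine base displaces the activated primary bromide. The two aryloxy groups on phosphorus are what later makes the olefination Z-selective.

Step 3
Reactants: 6 3-bromo-4-hydroxybenzaldehyde; 7 4-methoxyphenylboronic acid
Product: 8 6-hydroxy-4'-methoxybiphenyl-3-carbaldehyde
Conditions: Pd(PPh3)4 (3 mol %), K2CO3, dioxane/H2O, 90 °C
Reagents that add atoms: none
Why: Suzuki–Miyaura coupling of an electron-poor aryl bromide, which forms the future C9a–C9b bond. The free phenol and the aldehyde are tolerated under aqueous carbonate.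

Step 4
Reactants: 8 6-hydroxy-4'-methoxybiphenyl-3-carbaldehyde; 9 propiolic acid
Product: 10 5-formyl-4'-methoxybiphenyl-2-yl prop-2-ynoate
Conditions: DCC, DMAP (5 mol %), CH2Cl2, −20 °C to 0 °C
Reagents that add atoms: none
Why: Steglich esterification of an acidic phenol. The low temperature and the small amount of DMAP keep conjugate addition to the ynoate in check.

Step 5
Reactants: 10 5-formyl-4'-methoxybiphenyl-2-yl prop-2-ynoate
Product: 11 (3Z)-2,4'-dioxospiro[1-benzoxepine-5,1'-cyclohexa-2',5'-diene]-7-carbaldehyde
Conditions: Ph3PAuCl (5 mol %), AgOTf (5 mol %), H2O (2 equiv), ClCH2CH2Cl, 60 °C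
Reagents that add atoms: water, O
Why: Proposed new method: the cationic monovalent gold complex binds the electron-poor alkyne of 10 and makes its terminal (β) carbon electrophilic; the only ring carbon that is both activated (para to OMe) and within reach is the ipso carbon of the anisole ring (future C9b), which attacks anti to gold in a 7-endo-dig closure; water then converts the methoxy-substituted cation into the ketone with loss of methanol, and protodeauration leaves the CH=CH unit, whose Z geometry is enforced by the seven-membered ring; the closest known reaction types are the gold-catalysed dearomative ipso-cyclisation of 4-methoxyaryl alkynoates (five-membered spirolactones) and the ipso-cyclisation of biaryl ynones (six-membered spiroketones), so the step is new only in ring size; ring A cannot compete because its formyl and acyloxy groups deactivate it towards the 6-endo hydroarylation that would lead to a coumarin.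

Step 6
Reactants: 11 spirodienone lactone aldehyde; 5 diphenyl phosphonoacetamide of the protected chain
Product: 12 dienone lactone bearing the (Z)-cinnamamide chain
Conditions: 5, NaH, THF, 0 °C; then 11, −78 °C to −40 °C
Reagents that add atoms: none
Why: Horner–Wadsworth–Emmons olefination in its diaryl phosphonate variant. The electron-poor aryloxy groups make collapse of the first-formed adduct faster than its reversal, so the kinetic cis-oxaphosphetane delivers the Z-alkene of arm 2. The preformed soft carbanion reacts with the aromatic aldehyde far faster than with the lactone or with the neopentyl β-carbons of the dienone.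

Step 7
Reactants: 12 dienone lactone bearing the (Z)-cinnamamide chain
Product: 14 (S)-enone lactone bearing the (Z)-cinnamamide chain, via silyl dienol ether 13 (not isolated)
Conditions: Rh(OAc)2(H2O)[(S,S)-iPr-Phebox] (2 mol %; Phebox = 2,6-bis(oxazolinyl)phenyl), (EtO)2MeSiH (1.2 equiv), toluene, 40 °C; then 1 M HCl, THF, 0 °C
Reagents that add atoms: diethoxy(methyl)silane, CCO[SiH](C)OCC (its silyl group stands in 13 only and is lost on hydrolysis)
Why: Desymmetrising asymmetric conjugate hydrosilylation of a 4,4-disubstituted (spiro) cyclohexadienone, a known reaction type. The chiral rhodium hydride picks one of the two enantiotopic enone arms by reading the difference between the benzo carbon C9a and the lactone CH= at C9b, which sets C9b as S. The first addition gives the silyloxy diene 13, which is no longer an acceptor, so over-reduction is blocked, and the ketone-activated alkene reacts ahead of the ester- and amide-activated ones.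

Step 8
Reactants: 14 (S)-enone lactone bearing the (Z)-cinnamamide chain
Product: 15 bis(trifluoroacetate) salt of the deprotected (S)-enone lactone
Conditions: CF3CO2H, CH2Cl2, 0 °C to rt; evaporation
Reagents that add atoms: trifluoroacetic acid, OC(=O)C(F)(F)F
Why: Acidolysis of both tert-butyl carbamates. The amines are kept protonated and therefore cannot yet attack the lactone or the enone. After step 7 there is no dienone left that could undergo an acid-induced dienone–phenol rearrangement.

Step 9
Reactants: 15 bis(trifluoroacetate) salt of the deprotected (S)-enone lactone
Product: 18 target (4aR,9bS)-configured Z,Z-macrocycle CNP0159470.1, via free diamine 16 (not isolated), via macrolactam phenol 17 (not isolated)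
Conditions: slow addition of 15 (syringe pump, 12 h) to iPr2NEt (6 equiv), 2-pyridone (20 mol %), MeCN (final 1 mM), 40 °C
Reagents that add atoms: none
Why: Neutralisation frees diamine 16, an isomer of 18, whose primary N1 adds to the lactone carbonyl; collapse of the tetrahedral intermediate expels O5 as a phenoxide, so the acyl group moves from O to N and the seven-membered ring is traded for the 20-membered lactam of 17. The closest known reaction type is macrolactamisation through an aryl active ester, here built into the substrate, and ring D closes by exo attack on a trigonal acyl carbon (addition–elimination). The phenoxide of 17 then adds to the β-carbon of the one remaining enone in a 5-exo-trig oxa-Michael addition, the closure by which ortho–para phenol dimers form hexahydrodibenzofuranones, and protonation of the enolate gives ring B of 18. C4a is controlled by C9b: O5 hangs on the aryl group bonded to C9b and can reach only the enone face syn to that aryl group, so only the cis-fused (4aR,9bS) product can form. Because the other arm of ring C is already saturated, even a retro-oxa-Michael step leads back to the same 17, and the configuration cannot leak. The Z geometry of arm 1 is carried over from the ring and is not touched by the acyl transfer. The step needs N1 over N4 selectivity, 1,2- over 1,4-addition and ring closure over oligomerisation; these are secured by the lower hindrance of the primary amine towards a moderately reactive aryl ester, by the neopentyl position of both β-carbons next to C9b, and by high dilution. Acylation at N4 would place the acyl group three carbons away from free N1, from where a Zip-type transamidation through a six-membered intermediate leads to the same 20-membered secondary lactam.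

## Compound list

1 | N1,N4-bis-Boc-spermidine (tert-butyl N-(4-aminobutyl)-N-[3-(tert-butoxycarbonylamino)propyl]carbamate) | NCCCCN(CCCNC(=O)OC(C)(C)C)C(=O)OC(C)(C)C | starting material
2 | bromoacetyl bromide | O=C(Br)CBr | starting material
3 | N8-bromoacetyl-N1,N4-bis-Boc-spermidine | BrCC(=O)NCCCCN(CCCNC(=O)OC(C)(C)C)C(=O)OC(C)(C)C | intermediate
4 | diphenyl phosphite | O=[PH](Oc1ccccc1)Oc1ccccc1 | starting material
5 | N8-[2-(diphenoxyphosphoryl)acetyl]-N1,N4-bis-Boc-spermidine | O=P(Oc1ccccc1)(Oc1ccccc1)CC(=O)NCCCCN(CCCNC(=O)OC(C)(C)C)C(=O)OC(C)(C)C | intermediate
6 | 3-bromo-4-hydroxybenzaldehyde | O=Cc1ccc(O)c(Br)c1 | starting material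
7 | 4-methoxyphenylboronic acid | COc1ccc(cc1)B(O)O | starting material
8 | 6-hydroxy-4'-methoxybiphenyl-3-carbaldehyde | O=Cc1ccc(O)c(c1)-c1ccc(OC)cc1 | intermediate
9 | propiolic acid | C#CC(=O)O | starting material
10 | 5-formyl-4'-methoxybiphenyl-2-yl prop-2-ynoate | C#CC(=O)Oc1ccc(C=O)cc1-c1ccc(OC)cc1 | intermediate
11 | (3Z)-2,4'-dioxospiro[1-benzoxepine-5,1'-cyclohexa-2',5'-diene]-7-carbaldehyde | O=C1C=CC2(C=C1)/C=C\C(=O)Oc3ccc(C=O)cc32 | intermediate
12 | achiral spirodienone lactone with the (Z)-cinnamamide of N1,N4-bis-Boc-spermidine at C8 | O=C1C=CC2(C=C1)/C=C\C(=O)Oc3ccc(/C=C\C(=O)NCCCCN(CCCNC(=O)OC(C)(C)C)C(=O)OC(C)(C)C)cc32 | intermediate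
13 | (S)-diethoxy(methyl)silyl dienol ether of 14 | CCO[Si](C)(OCC)OC1=CC[C@]2(C=C1)/C=C\C(=O)Oc3ccc(/C=C\C(=O)NCCCCN(CCCNC(=O)OC(C)(C)C)C(=O)OC(C)(C)C)cc32 | intermediate
14 | (5S)-2,4'-dioxospiro[1-benzoxepine-5,1'-cyclohex-2'-ene] with the (Z)-cinnamamide of N1,N4-bis-Boc-spermidine at C7 of the benzoxepine (C8 in target numbering) | O=C1CC[C@]2(C=C1)/C=C\C(=O)Oc3ccc(/C=C\C(=O)NCCCCN(CCCNC(=O)OC(C)(C)C)C(=O)OC(C)(C)C)cc32 | intermediate
15 | bis(trifluoroacetate) salt of the (S)-enone lactone with free N1 and N4 | O=C1CC[C@]2(C=C1)/C=C\C(=O)Oc3ccc(/C=C\C(=O)NCCCC[NH2+]CCC[NH3+])cc32.[O-]C(=O)C(F)(F)F.[O-]C(=O)C(F)(F)F | intermediate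
16 | free diamine of the (S)-enone lactone | O=C1CC[C@]2(C=C1)/C=C\C(=O)Oc3ccc(/C=C\C(=O)NCCCCNCCCN)cc32 | intermediate
17 | (S)-configured 20-membered Z,Z-bis-lactam with free C5a phenol and ring C enone | O=C1CC[C@]2(C=C1)/C=C\C(=O)NCCCNCCCCNC(=O)/C=C\c3ccc(O)c2c3 | intermediate
18 | CNP0159470.1, (4aR,9bS)-configured Z,Z lunarine-type macrocycle | O=C1CC[C@]23/C=C\C(=O)NCCCNCCCCNC(=O)/C=C\c4ccc(c2c4)O[C@@H]3C1 | target

## Step count and least certain steps

Total step count: 9. Longest linear sequence: 7 (steps 3 to 9, from 6 and 7). The chain branch (steps 1 and 2) joins at step 6.

**Step 5 (Proposed new method).**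

- What may go wrong: the ester has to adopt its less stable s-cis conformation before the 7-endo closure can occur. Gold-catalysed hydration of the activated alkyne or its oligomerisation may therefore outrun the ipso attack.
- Traces of strong acid may also start a dienone–phenol rearrangement once the dienone has formed.
- Fallback with known chemistry: it sets out from 6 and comes back at 11. It makes the C9b–carbon bond intermolecularly and closes the lactone at the alkene instead.
- Suzuki–Miyaura coupling of 6 with 4-(tert-butyldimethylsilyloxy)phenylboronic acid (Pd(dppf)Cl2, K3PO4, dioxane) gives the silyl-protected biaryl phenol F1.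
- Acryloyl chloride and Et3N convert it into the aryl acrylate F2, and HF·pyridine frees the ring C phenol F3.
- PhI(OAc)2 in (CF3)2CHOH with allyltrimethylsilane (oxidative Hosomi–Sakurai allylation at the para carbon) gives the 4-allyl-4-aryl dienone F4.
- RuHCl(CO)(PPh3)3 moves the double bond into conjugation with nothing but C9b, giving the propenyl dienone F5.
- Ring-closing metathesis with the second-generation Hoveyda–Grubbs catalyst then closes the seven-membered, necessarily Z, enoate and gives 11.

**Step 9 (key step).**

- What may go wrong: the conjugated aryl ester is only moderately activated. Intermolecular aminolysis (oligomerisation) may compete with ring closure, N4 may be acylated in part, and reversible aza-Michael addition to the enone may tie up the amine.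
- Fallback: it sets out from 14 and comes back at 18. It separates the two events and changes the acyl donor.
- LiOH in THF/H2O opens the lactone of 14, and the phenoxide closes ring B at once, giving the tricyclic (Z)-acrylic acid F6.
- CF3CO2H removes both carbamates to give the amino acid F7.
- Diphenylphosphoryl azide with NaHCO3 in DMF at 0 °C under high dilution closes ring D through the mild acyl azide, which prefers the primary N1, and gives 18.

**Step 7.**

- What may go wrong: discrimination between the two enantiotopic arms may be poor, since the two groups at C9b that the catalyst must tell apart are both flat sp2 carbons.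
- Hydride transfer to the Z-enoate, or geometric erosion of arm 2 through reversible hydrometalation, is the second concern.
- Fallback: it sets out from 11 and comes back at 14. It moves the desymmetrisation to the small core and to a biocatalyst.
- An ene-reductase of the old yellow enzyme family (NADP+, glucose, glucose dehydrogenase, pH 7 buffer with cosolvent) reduces one enone arm of 11. This class of enzyme is known to desymmetrise 4,4-disubstituted cyclohexadienones. The product is the (S)-enone lactone aldehyde F8.
- F8 is then olefinated with 5 under the conditions of step 6 to give 14.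

**Step 6.**

- What may go wrong: Z-selectivity may be incomplete with a secondary-amide phosphonate, and conjugate addition of the carbanion to the dienone may occur if the temperature has to be raised.
- Fallback: it sets out from 3 and 11 and comes back at 12. It sets the geometry photochemically instead of kinetically.
- Arbuzov reaction of 3 with P(OEt)3 gives the diethyl phosphonoacetamide F9.
- Olefination of 11 with F9 under LiCl/DBU gives the (E)-cinnamamide dienone F10.
- Visible-light energy transfer with fac-Ir(ppy)3 (blue LED, MeCN) drives the contra-thermodynamic E to Z isomerisation of the cinnamamide. The sensitiser's triplet energy lies below that of the dienone, and the ring-locked alkene of arm 1 cannot isomerise. The product is 12, and recovered F10 is recycled.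

## Further compounds

F1 | step 5 | 4'-(tert-butyldimethylsilyloxy)-6-hydroxybiphenyl-3-carbaldehyde | O=Cc1ccc(O)c(c1)-c1ccc(O[Si](C)(C)C(C)(C)C)cc1
F2 | step 5 | 4'-(tert-butyldimethylsilyloxy)-5-formylbiphenyl-2-yl prop-2-enoate | C=CC(=O)Oc1ccc(C=O)cc1-c1ccc(O[Si](C)(C)C(C)(C)C)cc1
F3 | step 5 | 5-formyl-4'-hydroxybiphenyl-2-yl prop-2-enoate | C=CC(=O)Oc1ccc(C=O)cc1-c1ccc(O)cc1
F4 | step 5 | 4-formyl-2-[4-oxo-1-(prop-2-enyl)cyclohexa-2,5-dien-1-yl]phenyl prop-2-enoate | C=CCC1(C=CC(=O)C=C1)c1cc(C=O)ccc1OC(=O)C=C
F5 | step 5 | 4-formyl-2-{4-oxo-1-[(E)-prop-1-enyl]cyclohexa-2,5-dien-1-yl}phenyl prop-2-enoate | C/C=C/C1(C=CC(=O)C=C1)c1cc(C=O)ccc1OC(=O)C=C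
F6 | step 9 | (4aR,9bS)-tricyclic (Z)-acrylic acid with the (Z)-cinnamamide of N1,N4-bis-Boc-spermidine at C8 | O=C1CC[C@]2(/C=C\C(=O)O)c3cc(/C=C\C(=O)NCCCCN(CCCNC(=O)OC(C)(C)C)C(=O)OC(C)(C)C)ccc3O[C@@H]2C1
F7 | step 9 | (4aR,9bS)-tricyclic (Z)-acrylic acid with free N1 and N4 (seco amino acid of 18) | O=C1CC[C@]2(/C=C\C(=O)O)c3cc(/C=C\C(=O)NCCCCNCCCN)ccc3O[C@@H]2C1
F8 | step 7 | (3Z,5S)-2,4'-dioxospiro[1-benzoxepine-5,1'-cyclohex-2'-ene]-7-carbaldehyde | O=C1CC[C@]2(C=C1)/C=C\C(=O)Oc3ccc(C=O)cc32
F9 | step 6 | N8-[2-(diethoxyphosphoryl)acetyl]-N1,N4-bis-Boc-spermidine | CCOP(=O)(OCC)CC(=O)NCCCCN(CCCNC(=O)OC(C)(C)C)C(=O)OC(C)(C)C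
F10 | step 6 | (E)-cinnamamide isomer of 12 | O=C1C=CC2(C=C1)/C=C\C(=O)Oc3ccc(/C=C/C(=O)NCCCCN(CCCNC(=O)OC(C)(C)C)C(=O)OC(C)(C)C)cc32
A1 | alternative 1 | 3-bromo-4-{[(7R)-8-(tert-butyldimethylsilyloxymethyl)-1,4-dioxaspiro[4.5]dec-8-en-7-yl]oxy}benzaldehyde | O=Cc1ccc(O[C@@H]2CC3(OCCO3)CC=C2CO[Si](C)(C)C(C)(C)C)c(Br)c1
A2 | alternative 1 | (4aR,9bS)-3-oxohexahydrodibenzofuran-8,9b-diyl bis[(Z)-acrylic acid] | O=C1CC[C@]2(/C=C\C(=O)O)c3cc(/C=C\C(=O)O)ccc3O[C@@H]2C1
A3 | alternative 2 | N1,N8-bis[(Z)-4-hydroxycinnamoyl]spermidine | Oc1ccc(/C=C\C(=O)NCCCNCCCCNC(=O)/C=C\c2ccc(O)cc2)cc1
A4 | alternative 2 | achiral 20-membered Z,Z-bis-lactam with free phenol and ring C cross-conjugated dienone | O=C1C=CC2(C=C1)/C=C\C(=O)NCCCNCCCCNC(=O)/C=C\c3ccc(O)c2c3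
A5 | alternative 3 | 5-bromo-1-benzofuran-3-carbaldehyde | O=Cc1coc2ccc(Br)cc12
A6 | alternative 3 | (4aR,9bS)-8-bromo-3-oxo-1,2,3,4,4a,9b-hexahydrodibenzofuran-9b-carbaldehyde | O=C1CC[C@]2(C=O)c3cc(Br)ccc3O[C@@H]2C1
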